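## Retrosynthetic overview

1. The (3E,5E)-diene is cut at C4–C5 and C4–CH3: two palladium couplings on a 1,1-dibromoalkene join the ring A enal 34 to the alkyne 12.
2. The ring A enal comes from a ketone by isopropenyl addition and a [3,3] chromate transposition; the propyl-bearing carbon is fixed by equilibration inside a temporary trans-fused acetal.
3. Key bond: the quaternary C–CH2 bond of ring A is made by an anionic oxy-Cope rearrangement of the 1,2-adduct of a methoxyallyl zinc reagent to enone 18, with allylation of the resulting enolate in the same flask.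
4. Enone 18 comes from (S)-carvone (MeLi, allylic oxidation, excision of the isopropenyl group); alkyne 12 comes from (S)-pulegone (gem-dimethylation, retro-aldol, bromoformylation, Sonogashira, allylic diazene rearrangement).
5. No carbocycle is built: ring A is the carvone ring and the trimethyl-methylidene ring is the pulegone ring; only a temporary pyran acetal ring is closed (step 12) and reopened (step 15).

Assumption: (S)-(+)-carvone and (S)-(−)-pulegone are bought as single enantiomers; where a step is not fully diastereoselective the minor isomer is removed by chromatography.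

## Route

Step 1
Reactants: 1 (S)-(−)-pulegone
Product: 3 (3S)-2,2,3-trimethyl-6-(propan-2-ylidene)cyclohexan-1-one, via monomethyl ketone 2 (not isolated)
Conditions: LiN(i-Pr)2, THF, −78 °C; MeI, −78 → 0 °C; then LiN(i-Pr)2, −78 °C; MeI, −78 → 23 °C
Reagents that add atoms: iodomethane, CI
Why: Two kinetic α′-enolate alkylations; the isopropylidene group blocks the other α-carbon, so both methyl groups enter next to the bought C–CH3 stereocentre, which is not touched.

Step 2
Reactants: 3 (3S)-2,2,3-trimethyl-6-(propan-2-ylidene)cyclohexan-1-one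
Product: 4 (3S)-2,2,3-trimethylcyclohexan-1-one
Conditions: KOH, H2O–EtOH, reflux, acetone distilled off
Reagents that add atoms: none
Why: Retro-aldol reaction (conjugate hydration, then C–C cleavage) expels acetone; the stereocentre is β to the carbonyl and cannot epimerise.

Step 3
Reactants: 4 (3S)-2,2,3-trimethylcyclohexan-1-one
Product: 6 (4S)-2-bromo-3,3,4-trimethylcyclohex-1-ene-1-carbaldehyde, via iminium bromide 5 (not isolated)
Conditions: PBr3, DMF, CHCl3, 0 → 60 °C; aq. NaOAc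
Reagents that add atoms: N,N-dimethylformamide, CN(C)C=O; phosphorus tribromide, BrP(Br)Br; water, O
Why: Vilsmeier–Haack–Arnold bromoformylation; the ketone has one enolisable α-CH2, so the formyl carbon enters there and the carbonyl carbon becomes the vinyl bromide.

Step 4
Reactants: 6 (4S)-2-bromo-3,3,4-trimethylcyclohex-1-ene-1-carbaldehyde
Product: 7 (4S)-3,3,4-trimethyl-2-[(trimethylsilyl)ethynyl]cyclohex-1-ene-1-carbaldehyde
Conditions: ethynyltrimethylsilane, Pd(PPh3)2Cl2 (5 mol %), CuI (10 mol %), Et3N, THF, 50 °C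
Reagents that add atoms: ethynyltrimethylsilane, C#C[Si](C)(C)C
Why: Sonogashira coupling of the activated β-bromo enal; no stereocentre is involved.

Step 5
Reactants: 7 (4S)-3,3,4-trimethyl-2-[(trimethylsilyl)ethynyl]cyclohex-1-ene-1-carbaldehyde
Product: 9 [(4S)-2-ethynyl-3,3,4-trimethylcyclohex-1-en-1-yl]methanol, via silylated allylic alcohol 8 (not isolated)
Conditions: NaBH4, MeOH, 0 °C; then K2CO3, 23 °C
Reagents that add atoms: none
Why: 1,2-Reduction of the aldehyde by borohydride, then methanolysis of the alkynyl C–Si bond while the enyne is still conjugated and base-stable.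

Step 6
Reactants: 9 [(4S)-2-ethynyl-3,3,4-trimethylcyclohex-1-en-1-yl]methanol
Product: 12 (1S,3S)-1-ethynyl-2,2,3-trimethyl-6-methylidenecyclohexane, via sulfonylhydrazine 10 (not isolated), via allylic diazene 11 (not isolated)
Conditions: 2-nitrobenzenesulfonohydrazide, PPh3, diethyl azodicarboxylate, THF, −30 °C; then 23 °C
Reagents that add atoms: none
Why: Myers reductive 1,3-transposition: Mitsunobu N-alkylation and loss of sulfinic acid give the allylic diazene, which loses N2 in a concerted sigmatropic (retro-ene, 1,5-hydrogen) shift that moves the alkene exocyclic and delivers H to C1 anti to the pseudoaxial methyl of the neighbouring CMe2 group, so the ethynyl group ends equatorial and cis to the 3-methyl.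

Step 7
Reactants: 13 (S)-(+)-carvone
Product: 15 triethyl{[(1S,5S)-1,2-dimethyl-5-(prop-1-en-2-yl)cyclohex-2-en-1-yl]oxy}silane, via lithium alkoxide 14 (not isolated)
Conditions: MeLi, Et2O, −78 °C; then Et3SiOTf, −78 → 0 °C
Reagents that add atoms: methyllithium, [Li]C; triethylsilyl trifluoromethanesulfonate, CC[Si](CC)(CC)OS(=O)(=O)C(F)(F)F
Why: 1,2-Addition by axial attack anti to the equatorial isopropenyl group puts the new oxygen cis to it (expected to be moderately selective; minor epimer removed here or at 16), then O-silylation of the alkoxide.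

Step 8
Reactants: 15 triethyl{[(1S,5S)-1,2-dimethyl-5-(prop-1-en-2-yl)cyclohex-2-en-1-yl]oxy}silane
Product: 16 (4S,6S)-3,4-dimethyl-6-(prop-1-en-2-yl)-4-[(triethylsilyl)oxy]cyclohex-2-en-1-one
Conditions: CrO3, 3,5-dimethylpyrazole, CH2Cl2, −20 °C
Reagents that add atoms: chromium trioxide, O=[Cr](=O)=O
Why: Allylic C–H oxidation; the ring alkene has a single allylic CH2 (the other allylic ring carbon is quaternary), which becomes the enone carbonyl.

Step 9
Reactants: 16 (4S,6S)-3,4-dimethyl-6-(prop-1-en-2-yl)-4-[(triethylsilyl)oxy]cyclohex-2-en-1-one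
Product: 18 (4S)-3,4-dimethyl-4-[(triethylsilyl)oxy]cyclohex-2-en-1-one, via methoxy hydroperoxide 17 (not isolated)
Conditions: O3, MeOH, −78 °C; then FeSO4·7H2O, PhSH, −78 → 23 °C
Reagents that add atoms: none
Why: Hydrodealkenylation: Criegee ozonolysis of the electron-rich isopropenyl group (the enone C=C is spared), O–O cleavage by divalent iron, β-scission and hydrogen transfer from the thiol; the silyloxy stereocentre set in step 7 is untouched and now carries the chirality alone.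

Step 10
Reactants: 18 (4S)-3,4-dimethyl-4-[(triethylsilyl)oxy]cyclohex-2-en-1-one
Product: 19 (1R,4S)-1-(1-methoxyprop-2-en-1-yl)-3,4-dimethyl-4-[(triethylsilyl)oxy]cyclohex-2-en-1-ol
Conditions: CH2=CHCH2OMe, s-BuLi, THF, −78 °C; ZnCl2; then 18, −78 → 0 °C
Reagents that add atoms: allyl methyl ether, COCC=C
Why: γ-Selective 1,2-addition of the allylic zinc reagent (a homoenolate equivalent) by axial attack anti to the pseudoaxial silyloxy group puts the allyl unit trans to oxygen (moderate selectivity expected, epimer removed; the methoxy-bearing carbon is inconsequential).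

Step 11
Reactants: 19 (1R,4S)-1-(1-methoxyprop-2-en-1-yl)-3,4-dimethyl-4-[(triethylsilyl)oxy]cyclohex-2-en-1-ol
Product: 22 (3S,4S)-3-(3-methoxyprop-2-en-1-yl)-3,4-dimethyl-2-(prop-2-en-1-yl)-4-[(triethylsilyl)oxy]cyclohexan-1-one, via potassium alkoxide 20 (not isolated), via potassium enolate 21 (not isolated)
Conditions: KH, 18-crown-6, THF, 0 → 23 °C; then allyl bromide, −78 → 0 °C
Reagents that add atoms: allyl bromide, C=CCBr
Why: Anionic oxy-Cope rearrangement ([3,3]-sigmatropic): the allyl unit migrates suprafacially from the carbinol carbon to the β-carbon, forming the quaternary C–C bond on the face trans to the silyloxy group (3S), and the regiodefined enolate is then C-allylated.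

Step 12
Reactants: 22 (3S,4S)-3-(3-methoxyprop-2-en-1-yl)-3,4-dimethyl-2-(prop-2-en-1-yl)-4-[(triethylsilyl)oxy]cyclohexan-1-one
Product: 25 (4aS,5S,8aS)-2-methoxy-4a,8a-dimethyl-5-(prop-2-en-1-yl)octahydro-2H-chromen-6-one, via hydroxy dimethyl acetal 23 (not isolated), via epimeric bicyclic acetal 24 (not isolated)
Conditions: p-TsOH·H2O (cat.), MeOH, 23 °C; then NaOMe (excess), MeOH, 23 °C
Reagents that add atoms: methanol, CO
Why: Acid-catalysed acetal exchange, desilylation and ring closure give the trans-fused cyclic methyl acetal; base epimerisation of the ketone α-carbon (thermodynamic control) then puts the allyl group equatorial, because the axial epimer is syn-diaxial to the angular methyl.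

Step 13
Reactants: 25 (4aS,5S,8aS)-2-methoxy-4a,8a-dimethyl-5-(prop-2-en-1-yl)octahydro-2H-chromen-6-one
Product: 27 (4aS,5S,8aS)-5-(3-hydroxypropyl)-2-methoxy-4a,8a-dimethyloctahydro-2H-chromen-6-one, via alkylborane 26 (not isolated)
Conditions: 9-BBN, THF, 23 °C; then aq. NaOH, H2O2, 0 °C
Reagents that add atoms: hydrogen peroxide, OO
Why: Anti-Markovnikov hydroboration–oxidation of the terminal alkene; 9-BBN leaves the hindered ketone alone and the α-carbon is already the thermodynamic epimer.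

Step 14
Reactants: 27 (4aS,5S,8aS)-5-(3-hydroxypropyl)-2-methoxy-4a,8a-dimethyloctahydro-2H-chromen-6-one
Product: 28 (4aS,5S,8aS)-5-{3-[(tert-butyldiphenylsilyl)oxy]propyl}-2-methoxy-4a,8a-dimethyloctahydro-2H-chromen-6-one
Conditions: t-BuPh2SiCl, imidazole, DMF, 23 °C
Reagents that add atoms: tert-butyl(chloro)diphenylsilane, CC(C)(C)[Si](Cl)(c1ccccc1)c1ccccc1
Why: Silyl ether formation protects the primary alcohol for the chromium oxidation of step 18.

Step 15
Reactants: 28 (4aS,5S,8aS)-5-{3-[(tert-butyldiphenylsilyl)oxy]propyl}-2-methoxy-4a,8a-dimethyloctahydro-2H-chromen-6-one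
Product: 29 (4aS,5S,8aS)-5-{3-[(tert-butyldiphenylsilyl)oxy]propyl}-2-hydroxy-4a,8a-dimethyloctahydro-2H-chromen-6-one
Conditions: pyridinium p-toluenesulfonate, acetone–H2O, 50 °C
Reagents that add atoms: water, O
Why: Acid hydrolysis of the methyl acetal to the lactol unmasks the aldehyde and the tertiary alcohol; the silyl ether survives.

Step 16
Reactants: 29 (4aS,5S,8aS)-5-{3-[(tert-butyldiphenylsilyl)oxy]propyl}-2-hydroxy-4a,8a-dimethyloctahydro-2H-chromen-6-one
Product: 30 (2S,3S,4S)-2-{3-[(tert-butyldiphenylsilyl)oxy]propyl}-3-(4,4-dibromobut-3-en-1-yl)-4-hydroxy-3,4-dimethylcyclohexan-1-one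
Conditions: CBr4, PPh3, Zn, CH2Cl2, 23 °C, 24 h; then 29, 23 °C
Reagents that add atoms: carbon tetrabromide, BrC(Br)(Br)Br
Why: Ramirez–Corey–Fuchs dibromo-olefination (Wittig type) of the open hydroxy-aldehyde form of the lactol; the hindered ketone does not react.

Step 17
Reactants: 30 (2S,3S,4S)-2-{3-[(tert-butyldiphenylsilyl)oxy]propyl}-3-(4,4-dibromobut-3-en-1-yl)-4-hydroxy-3,4-dimethylcyclohexan-1-one
Product: 31 (1S,2S,3S,4RS)-3-{3-[(tert-butyldiphenylsilyl)oxy]propyl}-2-(4,4-dibromobut-3-en-1-yl)-1,2-dimethyl-4-(prop-1-en-2-yl)cyclohexane-1,4-diol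
Conditions: CH2=C(CH3)MgBr (4 equiv), CeCl3, THF, −78 → 0 °C
Reagents that add atoms: isopropenylmagnesium bromide, CC(=C)[Mg]Br
Why: 1,2-Addition of the organocerium reagent to the hindered ketone without enolisation, so the neighbouring stereocentre keeps its configuration; the new carbinol centre is destroyed in step 18.

Step 18
Reactants: 31 (1S,2S,3S,4RS)-3-{3-[(tert-butyldiphenylsilyl)oxy]propyl}-2-(4,4-dibromobut-3-en-1-yl)-1,2-dimethyl-4-(prop-1-en-2-yl)cyclohexane-1,4-diol
Product: 34 (2Z)-2-[(2R,3S,4S)-2-{3-[(tert-butyldiphenylsilyl)oxy]propyl}-3-(4,4-dibromobut-3-en-1-yl)-4-hydroxy-3,4-dimethylcyclohexylidene]propanal, via tertiary chlorochromate ester 32 (not isolated), via rearranged chlorochromate ester 33 (not isolated)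
Conditions: [C5H5NH][CrO3Cl], NaOAc, 4 Å molecular sieves, CH2Cl2, 23 °C
Reagents that add atoms: pyridinium chlorochromate, [O-][Cr](=O)(=O)Cl.c1cc[nH+]cc1
Why: Babler–Dauben oxidative transposition: [3,3]-sigmatropic shift of the tertiary allylic chromate ester, then oxidation, gives the tetrasubstituted enal; the Z isomer (CHO syn to the substituted ring carbon) is expected to be the less strained one, and the geometric isomers should equilibrate under the acidic conditions.

Step 19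
Reactants: 12 (1S,3S)-1-ethynyl-2,2,3-trimethyl-6-methylidenecyclohexane; 34 (2Z)-2-[(2R,3S,4S)-2-{3-[(tert-butyldiphenylsilyl)oxy]propyl}-3-(4,4-dibromobut-3-en-1-yl)-4-hydroxy-3,4-dimethylcyclohexylidene]propanal
Product: 36 (2Z)-2-[(2R,3S,4S)-3-{(3Z,5E)-4-bromo-6-[(1R,3S)-2,2,3-trimethyl-6-methylidenecyclohexyl]hexa-3,5-dien-1-yl}-2-{3-[(tert-butyldiphenylsilyl)oxy]propyl}-4-hydroxy-3,4-dimethylcyclohexylidene]propanal, via alkenylboronate 35 (not isolated)
Conditions: 12, pinacolborane, Cp2Zr(H)Cl (5 mol %), CH2Cl2, 23 °C; then 34, Pd(PPh3)4 (5 mol %), TlOEt, THF–H2O, 23 °C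
Reagents that add atoms: none
Why: Syn hydroboration of the terminal alkyne (faster than the hindered 1,1-disubstituted alkene) gives the E-alkenylboronate, and Suzuki–Miyaura coupling occurs only at the bromide trans to the alkyl chain, with retention.

Step 20
Reactants: 36 (2Z)-2-[(2R,3S,4S)-3-{(3Z,5E)-4-bromo-6-[(1R,3S)-2,2,3-trimethyl-6-methylidenecyclohexyl]hexa-3,5-dien-1-yl}-2-{3-[(tert-butyldiphenylsilyl)oxy]propyl}-4-hydroxy-3,4-dimethylcyclohexylidene]propanal
Product: 37 (2Z)-2-[(2R,3S,4S)-2-{3-[(tert-butyldiphenylsilyl)oxy]propyl}-4-hydroxy-3,4-dimethyl-3-{(3E,5E)-4-methyl-6-[(1R,3S)-2,2,3-trimethyl-6-methylidenecyclohexyl]hexa-3,5-dien-1-yl}cyclohexylidene]propanal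
Conditions: Me2Zn, Pd(P(t-Bu)3)2 (3 mol %), THF, 23 °C
Reagents that add atoms: dimethylzinc, C[Zn]C
Why: Negishi coupling with retention of alkene geometry replaces the remaining bromide by methyl and completes the (3E,5E)-diene.

Step 21
Reactants: 37 (2Z)-2-[(2R,3S,4S)-2-{3-[(tert-butyldiphenylsilyl)oxy]propyl}-4-hydroxy-3,4-dimethyl-3-{(3E,5E)-4-methyl-6-[(1R,3S)-2,2,3-trimethyl-6-methylidenecyclohexyl]hexa-3,5-dien-1-yl}cyclohexylidene]propanal
Product: 38 (2Z)-2-[(2R,3S,4S)-4-hydroxy-2-(3-hydroxypropyl)-3,4-dimethyl-3-{(3E,5E)-4-methyl-6-[(1R,3S)-2,2,3-trimethyl-6-methylidenecyclohexyl]hexa-3,5-dien-1-yl}cyclohexylidene]propanal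
Conditions: Bu4NF, AcOH, THF, 23 °C
Reagents that add atoms: none
Why: Fluoride desilylation of the primary silyl ether under buffered conditions leaves the enal, the diene and the exocyclic alkene intact.

## Compound list

1 | (S)-(−)-pulegone, (5S)-5-methyl-2-(propan-2-ylidene)cyclohexan-1-one | C[C@H]1CCC(=C(C)C)C(=O)C1 | starting material
2 | (3S)-2,3-dimethyl-6-(propan-2-ylidene)cyclohexan-1-one, C2 epimers | C[C@H]1CCC(=C(C)C)C(=O)C1C | intermediate (not isolated)
3 | (3S)-2,2,3-trimethyl-6-(propan-2-ylidene)cyclohexan-1-one | C[C@H]1CCC(=C(C)C)C(=O)C1(C)C | intermediate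
4 | (3S)-2,2,3-trimethylcyclohexan-1-one | C[C@H]1CCCC(=O)C1(C)C | intermediate
5 | N-{[(4S)-2-bromo-3,3,4-trimethylcyclohex-1-en-1-yl]methylidene}-N-methylmethanaminium bromide | C[C@H]1CCC(C=[N+](C)C)=C(Br)C1(C)C.[Br-] | intermediate (not isolated)
6 | (4S)-2-bromo-3,3,4-trimethylcyclohex-1-ene-1-carbaldehyde | C[C@H]1CCC(C=O)=C(Br)C1(C)C | intermediate
7 | (4S)-3,3,4-trimethyl-2-[(trimethylsilyl)ethynyl]cyclohex-1-ene-1-carbaldehyde | C[C@H]1CCC(C=O)=C(C#C[Si](C)(C)C)C1(C)C | intermediate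
8 | {(4S)-3,3,4-trimethyl-2-[(trimethylsilyl)ethynyl]cyclohex-1-en-1-yl}methanol | C[C@H]1CCC(CO)=C(C#C[Si](C)(C)C)C1(C)C | intermediate (not isolated)
9 | [(4S)-2-ethynyl-3,3,4-trimethylcyclohex-1-en-1-yl]methanol | C[C@H]1CCC(CO)=C(C#C)C1(C)C | intermediate
10 | N-{[(4S)-2-ethynyl-3,3,4-trimethylcyclohex-1-en-1-yl]methyl}-2-nitrobenzenesulfonohydrazide (alkylated on the sulfonyl nitrogen) | C[C@H]1CCC(CN(N)S(=O)(=O)c2ccccc2[N+](=O)[O-])=C(C#C)C1(C)C | intermediate (not isolated)
11 | {[(4S)-2-ethynyl-3,3,4-trimethylcyclohex-1-en-1-yl]methyl}diazene | C[C@H]1CCC(CN=N)=C(C#C)C1(C)C | intermediate (not isolated)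
12 | (1S,3S)-1-ethynyl-2,2,3-trimethyl-6-methylidenecyclohexane (ethynyl cis to the 3-methyl) | C=C1CC[C@H](C)C(C)(C)[C@@H]1C#C | intermediate
13 | (S)-(+)-carvone, (5S)-2-methyl-5-(prop-1-en-2-yl)cyclohex-2-en-1-one | CC1=CC[C@H](C(C)=C)CC1=O | starting material
14 | lithium (1S,5S)-1,2-dimethyl-5-(prop-1-en-2-yl)cyclohex-2-en-1-olate (O cis to isopropenyl) | CC1=CC[C@H](C(C)=C)C[C@]1(C)[O-].[Li+] | intermediate (not isolated)
15 | triethyl{[(1S,5S)-1,2-dimethyl-5-(prop-1-en-2-yl)cyclohex-2-en-1-yl]oxy}silane | CC1=CC[C@H](C(C)=C)C[C@]1(C)O[Si](CC)(CC)CC | intermediate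
16 | (4S,6S)-3,4-dimethyl-6-(prop-1-en-2-yl)-4-[(triethylsilyl)oxy]cyclohex-2-en-1-one | CC1=CC(=O)[C@H](C(C)=C)C[C@]1(C)O[Si](CC)(CC)CC | intermediate
17 | (4S,6R)-6-(1-hydroperoxy-1-methoxyethyl)-3,4-dimethyl-4-[(triethylsilyl)oxy]cyclohex-2-en-1-one | CC1=CC(=O)[C@H](C(C)(OC)OO)C[C@]1(C)O[Si](CC)(CC)CC | intermediate (not isolated)
18 | (4S)-3,4-dimethyl-4-[(triethylsilyl)oxy]cyclohex-2-en-1-one | CC1=CC(=O)CC[C@]1(C)O[Si](CC)(CC)CC | intermediate
19 | (1R,4S)-1-(1-methoxyprop-2-en-1-yl)-3,4-dimethyl-4-[(triethylsilyl)oxy]cyclohex-2-en-1-ol (both epimers at the methoxy carbon) | CC1=C[C@@](O)(C(OC)C=C)CC[C@]1(C)O[Si](CC)(CC)CC | intermediate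
20 | potassium alkoxide of 19 | CC1=C[C@@]([O-])(C(OC)C=C)CC[C@]1(C)O[Si](CC)(CC)CC.[K+] | intermediate (not isolated)
21 | potassium (3S,4S)-3-(3-methoxyprop-2-en-1-yl)-3,4-dimethyl-4-[(triethylsilyl)oxy]cyclohex-1-en-1-olate | COC=CC[C@@]1(C)C=C([O-])CC[C@]1(C)O[Si](CC)(CC)CC.[K+] | intermediate (not isolated)
22 | (3S,4S)-3-(3-methoxyprop-2-en-1-yl)-3,4-dimethyl-2-(prop-2-en-1-yl)-4-[(triethylsilyl)oxy]cyclohexan-1-one (C2 epimers, enol ether E/Z) | COC=CC[C@@]1(C)C(CC=C)C(=O)CC[C@]1(C)O[Si](CC)(CC)CC | intermediate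
23 | (3S,4S)-3-(3,3-dimethoxypropyl)-4-hydroxy-3,4-dimethyl-2-(prop-2-en-1-yl)cyclohexan-1-one | COC(OC)CC[C@@]1(C)C(CC=C)C(=O)CC[C@]1(C)O | intermediate (not isolated)
24 | (4aS,8aS)-2-methoxy-4a,8a-dimethyl-5-(prop-2-en-1-yl)octahydro-2H-chromen-6-one, C5 epimers | COC1CC[C@@]2(C)C(CC=C)C(=O)CC[C@]2(C)O1 | intermediate (not isolated)
25 | (4aS,5S,8aS)-2-methoxy-4a,8a-dimethyl-5-(prop-2-en-1-yl)octahydro-2H-chromen-6-one (trans-fused, allyl equatorial and cis to the ring oxygen, anomers) | COC1CC[C@@]2(C)[C@H](CC=C)C(=O)CC[C@]2(C)O1 | intermediate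
26 | B-alkyl-9-borabicyclo[3.3.1]nonane adduct of 25 | COC1CC[C@@]2(C)[C@H](CCCB3C4CCCC3CCC4)C(=O)CC[C@]2(C)O1 | intermediate (not isolated)
27 | (4aS,5S,8aS)-5-(3-hydroxypropyl)-2-methoxy-4a,8a-dimethyloctahydro-2H-chromen-6-one | COC1CC[C@@]2(C)[C@H](CCCO)C(=O)CC[C@]2(C)O1 | intermediate
28 | (4aS,5S,8aS)-5-{3-[(tert-butyldiphenylsilyl)oxy]propyl}-2-methoxy-4a,8a-dimethyloctahydro-2H-chromen-6-one | COC1CC[C@@]2(C)[C@H](CCCO[Si](c3ccccc3)(c3ccccc3)C(C)(C)C)C(=O)CC[C@]2(C)O1 | intermediate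
29 | (4aS,5S,8aS)-5-{3-[(tert-butyldiphenylsilyl)oxy]propyl}-2-hydroxy-4a,8a-dimethyloctahydro-2H-chromen-6-one (lactol) | OC1CC[C@@]2(C)[C@H](CCCO[Si](c3ccccc3)(c3ccccc3)C(C)(C)C)C(=O)CC[C@]2(C)O1 | intermediate
30 | (2S,3S,4S)-2-{3-[(tert-butyldiphenylsilyl)oxy]propyl}-3-(4,4-dibromobut-3-en-1-yl)-4-hydroxy-3,4-dimethylcyclohexan-1-one | BrC(Br)=CCC[C@@]1(C)[C@H](CCCO[Si](c2ccccc2)(c2ccccc2)C(C)(C)C)C(=O)CC[C@]1(C)O | intermediate
31 | (1S,2S,3S,4RS)-3-{3-[(tert-butyldiphenylsilyl)oxy]propyl}-2-(4,4-dibromobut-3-en-1-yl)-1,2-dimethyl-4-(prop-1-en-2-yl)cyclohexane-1,4-diol | BrC(Br)=CCC[C@@]1(C)[C@H](CCCO[Si](c2ccccc2)(c2ccccc2)C(C)(C)C)C(O)(C(C)=C)CC[C@]1(C)O | intermediate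
32 | tertiary allylic chlorochromate ester of 31 | BrC(Br)=CCC[C@@]1(C)[C@H](CCCO[Si](c2ccccc2)(c2ccccc2)C(C)(C)C)C(O[Cr](=O)(=O)Cl)(C(C)=C)CC[C@]1(C)O | intermediate (not isolated)
33 | primary allylic chlorochromate ester formed by the 3,3-shift | BrC(Br)=CCC[C@@]1(C)[C@H](CCCO[Si](c2ccccc2)(c2ccccc2)C(C)(C)C)/C(=C(/C)CO[Cr](=O)(=O)Cl)CC[C@]1(C)O | intermediate (not isolated)
34 | (2Z)-2-[(2R,3S,4S)-2-{3-[(tert-butyldiphenylsilyl)oxy]propyl}-3-(4,4-dibromobut-3-en-1-yl)-4-hydroxy-3,4-dimethylcyclohexylidene]propanal | BrC(Br)=CCC[C@@]1(C)[C@H](CCCO[Si](c2ccccc2)(c2ccccc2)C(C)(C)C)/C(=C(/C)C=O)CC[C@]1(C)O | intermediate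
35 | 4,4,5,5-tetramethyl-2-{(E)-2-[(1R,3S)-2,2,3-trimethyl-6-methylidenecyclohexyl]ethenyl}-1,3,2-dioxaborolane | C=C1CC[C@H](C)C(C)(C)[C@@H]1/C=C/B1OC(C)(C)C(C)(C)O1 | intermediate (not isolated)
36 | (2Z)-2-[(2R,3S,4S)-3-{(3Z,5E)-4-bromo-6-[(1R,3S)-2,2,3-trimethyl-6-methylidenecyclohexyl]hexa-3,5-dien-1-yl}-2-{3-[(tert-butyldiphenylsilyl)oxy]propyl}-4-hydroxy-3,4-dimethylcyclohexylidene]propanal | C=C1CC[C@H](C)C(C)(C)[C@@H]1/C=C/C(Br)=C/CC[C@@]1(C)[C@H](CCCO[Si](c2ccccc2)(c2ccccc2)C(C)(C)C)/C(=C(/C)C=O)CC[C@]1(C)O | intermediate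
37 | (2Z)-2-[(2R,3S,4S)-2-{3-[(tert-butyldiphenylsilyl)oxy]propyl}-4-hydroxy-3,4-dimethyl-3-{(3E,5E)-4-methyl-6-[(1R,3S)-2,2,3-trimethyl-6-methylidenecyclohexyl]hexa-3,5-dien-1-yl}cyclohexylidene]propanal | C=C1CC[C@H](C)C(C)(C)[C@@H]1/C=C/C(C)=C/CC[C@@]1(C)[C@H](CCCO[Si](c2ccccc2)(c2ccccc2)C(C)(C)C)/C(=C(/C)C=O)CC[C@]1(C)O | intermediate
38 | (2Z)-2-[(2R,3S,4S)-4-hydroxy-2-(3-hydroxypropyl)-3,4-dimethyl-3-{(3E,5E)-4-methyl-6-[(1R,3S)-2,2,3-trimethyl-6-methylidenecyclohexyl]hexa-3,5-dien-1-yl}cyclohexylidene]propanal (CNP0155943.1) | C=C1CC[C@H](C)C(C)(C)[C@@H]1/C=C/C(C)=C/CC[C@@]1(C)[C@H](CCCO)/C(=C(/C)C=O)CC[C@]1(C)O | target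

## Step count and risks

Total step count: 21. Longest linear sequence: 15 steps (steps 7 to 21, from (S)-carvone); the pulegone branch (steps 1 to 6) joins in step 19.

The three steps most likely to fail:

Step 1. The second enolisation of the monomethyl ketone 2 may go to the γ-methyl groups of the isopropylidene unit instead of the now tertiary α′-carbon, giving mixtures. The fallback sets out from 1 and comes back at 4, and replaces the built-in blocking group by a removable one. Retro-aldol cleavage of 1 (KOH, H2O–EtOH, reflux) gives (3S)-3-methylcyclohexan-1-one F1. Formylation at the less hindered α-carbon (HCO2Et, NaH) gives the hydroxymethylidene ketone F2, which n-BuSH and p-TsOH convert into the butylthiomethylidene ketone F3. Double methylation of the only free α-carbon (KOt-Bu, MeI) gives the blocked trimethyl ketone F4, and KOH in aqueous diethylene glycol at reflux removes the blocking group to give 4.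

Step 11, together with the face selectivity of step 10. The 1,2-addition is controlled only by a 1,4-relationship to the silyloxy carbon, and the [3,3] shift must form a quaternary carbon next to a fully substituted one; the alkoxide may fragment back to the enone instead. The fallback sets out from 18 and comes back at 25, and replaces the sigmatropic shift by a conjugate addition, whose anti relationship to a γ-silyloxy group is well established. The Grignard reagent from 2-(2-bromoethyl)-1,3-dioxolane with CuBr·SMe2 and Me3SiCl (THF, −78 °C) gives the trimethylsilyl enol ether F5. MeLi and then allyl bromide convert it into the dioxolane ketone F6. Under the conditions of step 12 (p-TsOH in MeOH, then NaOMe), F6 gives 25.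

Step 18. The chromate shift may give the tetrasubstituted enal as a mixture of geometric isomers, or mainly the unwanted one. The fallback sets out from 30 and comes back at 34, and builds the alkene by olefination, so the isomers can be separated one oxidation level earlier. Horner–Wadsworth–Emmons reaction of 30 with diethyl (1-cyanoethyl)phosphonate (NaH, THF, reflux) gives the unsaturated nitrile F7; the isomer with the nitrile syn to the propyl-bearing carbon is separated and the other is recycled by iodine-catalysed photoisomerisation. i-Bu2AlH (toluene, −78 °C) followed by dilute acid gives 34.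

Further compounds

F1 | step 1 | (3S)-3-methylcyclohexan-1-one | C[C@H]1CCCC(=O)C1
F2 | step 1 | (5S)-2-(hydroxymethylidene)-5-methylcyclohexan-1-one | C[C@H]1CCC(=CO)C(=O)C1
F3 | step 1 | (5S)-2-[(butylsulfanyl)methylidene]-5-methylcyclohexan-1-one | C[C@H]1CCC(=CSCCCC)C(=O)C1
F4 | step 1 | (3S)-6-[(butylsulfanyl)methylidene]-2,2,3-trimethylcyclohexan-1-one | C[C@H]1CCC(=CSCCCC)C(=O)C1(C)C
F5 | step 11 | {[(3S,4S)-3-[2-(1,3-dioxolan-2-yl)ethyl]-3,4-dimethyl-4-[(triethylsilyl)oxy]cyclohex-1-en-1-yl]oxy}trimethylsilane | O1CCOC1CC[C@@]2(C)C=C(O[Si](C)(C)C)CC[C@]2(C)O[Si](CC)(CC)CC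
F6 | step 11 | (3S,4S)-3-[2-(1,3-dioxolan-2-yl)ethyl]-3,4-dimethyl-2-(prop-2-en-1-yl)-4-[(triethylsilyl)oxy]cyclohexan-1-one (C2 epimers) | O1CCOC1CC[C@@]2(C)C(CC=C)C(=O)CC[C@]2(C)O[Si](CC)(CC)CC
F7 | step 18 | (2Z)-2-[(2R,3S,4S)-2-{3-[(tert-butyldiphenylsilyl)oxy]propyl}-3-(4,4-dibromobut-3-en-1-yl)-4-hydroxy-3,4-dimethylcyclohexylidene]propanenitrile | BrC(Br)=CCC[C@@]1(C)[C@H](CCCO[Si](c2ccccc2)(c2ccccc2)C(C)(C)C)/C(=C(/C)C#N)CC[C@]1(C)O
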